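Watch G. Ochre and violet are one charge stopped at two times.

| flask | J | X | E | remark | time |
|---|---|---|---|---|---|
| Monday's | 0.25 M | 0.12 M | 0.275 M | run made earlier |  |
| Saturday's | 0.25 M | 0.19 M | 0.275 M | run made earlier |  |
| ochre | 0.25 M | 0.250 M | 0.275 M |  | 5.0 min |
| violet | 0.25 M | 0.250 M | 0.275 M |  | 10 min |

| run | time / min | G / % | Q / % | J / % |
|---|---|---|---|---|
| Monday's | 1.00 | 2 | 24 | 46 |
| Monday's | 2.00 | 6 | 27 | 28 |
| Monday's | 3.00 | 10 | 26 | 25 |
| Monday's | 4.00 | 13 | 23 | 18 |
| Monday's | 5.00 | 15 | 24 | 18 |
| Saturday's | 0.417 | 0 | 23 | 62 |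
| Saturday's | 0.833 | 2 | 34 | 42 |
| Saturday's | 1.33 | 2 | 38 | 31 |
| Saturday's | 2.50 | 11 | 44 | 22 |
| Saturday's | 5.00 | 19 | 37 | 9 |

(scatter of a reading: 1.5 percentage points)

- in percentages every species weighs as the J in it: one Z or L counts as two
- for G the Z are counted in
- as a solid, counted per litre of solution: E
- on the list of suspects stand: J + X -> Q; D + Q -> G; J + G <-> Z; E <-> D; 2 J -> L
- at the start none of E is in solution
- in an amount of G, one Z counts as one G

- which of these there is most of at the end, counted by the J in it, ochre (J / Q / G)
- which of these there is most of at the end, counted by the J in it, violet (J / Q / G)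
- amount of the one of these that there is most of at the end, in percent of the J charged, ochre
- amount of the one of these that there is most of at the end, in percent of the J charged, violet

In the flask, J goes with X into Q, Q goes on to G, and part of J goes missing from the readings. At the last reading, J + Q + G falls short by 43.0 % in Monday's run and by 35.0 % in Saturday's. A straight line through these two, carried to 0.250 M of X, puts our own loss at:

lost = 28.1 %, so Q + G + J = 71.9 %

Saturday's run gained G at 3.80 % min⁻¹ on average. Call this mean gain of G per minute the G pace. The scatter of one reading makes it uncertain by 3 percentage points at the violet time.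

Ochre: G = 19.0 %, and with Saturday's J of 9 %, Q = 43.9 %

Violet: G = 38.0 %, and with J left out of the count, Q = 33.9 %

So we expect Q on top in ochre and, narrowly, G ahead of Q in violet. Leave the solid E alone: D + Q -> G stands among the suspects, so G draws on E, and the E ceiling, E charged over J charged, is 110 %, above our violet G.

The forecast gives Q at 49 % in ochre and Q at 38 % in violet, “nearly a toss-up”, so on violet it parts from us.

The flask gives Q at 48.9 % in ochre, and G at 41.0 % in violet, with Q at 32.5 %.

    J + X → Q (k = 0.0720 M⁻¹ s⁻¹)
    D + Q → G (k = 0.540 M⁻¹ s⁻¹)
    J + G ⇌ Z, settled at all times (K = 5.60 M⁻¹)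
    E ⇌ D, rate k4*(cs4 - [D]) while solid is left; crystals form when [D] > cs4 (solubility = 19.0 mM, k = 0.0110 s⁻¹)
    2 J → L (k = 0.0180 M⁻¹ s⁻¹)

In violet, Q was made 7.81 times faster than it was used up at 0.627 min, each step taken net, and by 5.00 min the step J + X had behind it 94 % of its turnover up to 10.0 min. From then to 10.0 min in violet, G rose from 20.4 % to 41.0 % while Q fell from 48.9 % to 32.5 %, and the mean G pace of violet over its whole run is 4.10 % min⁻¹. For a neighbouring flask, violet with 0.069 M of E, our pace reckons G at 38.0 %, but its E ceiling is 27.6 %. In that flask E is the limiting reagent, with 0 % of its charge left at 10.0 min, and G stands at 27.6 %.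

The runs were computed with made-up constants, and the scatter is random.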